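The runs are calculated on assumed constants; noise was put on by code.

If a computed curve is to be believed on a new flask, its books must close first, so I kept a ledger of the starting material, here c(starting material) = 0.50 M against 2.00 equiv of coupling partner.

| flask | starting material | coupling partner | remark | time |
|---|---|---|---|---|
| south-east | 0.70 M | 2 equiv | run made earlier |  |
| west | 1.1 M | 2 equiv | run made earlier |  |
| south | 0.50 M | 1 equiv | run made earlier |  |
| flask | 0.50 M | 2.00 equiv |  | 15 d |

| run | time / d | target / % | isomer of the product A / % | starting material / % |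
|---|---|---|---|---|
| south-east | 2.00 | 27 | 15 | 34 |
| south-east | 4.00 | 35 | 21 | 21 |
| south-east | 6.00 | 37 | 25 | 15 |
| south-east | 8.00 | 36 | 29 | 17 |
| south-east | 10.0 | 37 | 32 | 12 |
| south-east | 12.0 | 35 | 34 | 10 |
| south-east | 15.0 | 35 | 39 | 9 |
| west | 0.833 | 16 | 8 | 47 |
| west | 2.50 | 34 | 17 | 23 |
| west | 4.00 | 37 | 24 | 16 |
| west | 6.00 | 37 | 28 | 13 |
| west | 10.0 | 40 | 32 | 8 |
| west | 12.0 | 37 | 36 | 7 |
| west | 15.0 | 34 | 43 | 7 |
| south | 3.00 | 17 | 11 | 56 |
| south | 6.00 | 25 | 20 | 43 |
| south | 10.0 | 27 | 23 | 36 |
| south | 12.0 | 26 | 24 | 34 |
| south | 15.0 | 25 | 30 | 31 |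

(scatter of a reading: 1.5 percentage points)



- ratio of target to isomer of the product A at 8.0 h
- ratio of target to isomer of the product A at 15 d

In the south-east run at 15.0 d, 9 % of the charge remained, 35 % stood as target and 39 % as isomer of the product A. That left 17.0 % in no column. The material was consumed, but I could not read where it went. Pooling the last readings of the three runs, I divided the missing material by the starting material consumed and got 18.6 %, a reading with its scatter, which I call the unread share. I committed to that share at 15 d for the new flask.

The forecast gave 2 at 8.0 h and 0.85 at 15 d, noting: “The target plateaus and then sags while the isomer keeps growing”.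

The flask gave 2.48 and 0.868, so the forecast was lower at the early time and within tolerance at the late one.

    starting material + coupling partner → intermediate + released group (k = 0.0270 M⁻¹ h⁻¹)
    intermediate ⇌ target (K = 8.40, k = 0.0530 h⁻¹)
    intermediate ⇌ isomer of the product A (K = 47.0, k = 0.0190 h⁻¹)
    target ⇌ isomer of the product B (K = 0.440, k = 0.0440 h⁻¹)
    2 coupling partner → homo dimer (k = 0.00780 M⁻¹ h⁻¹)

At 15 d, target in the flask was made more slowly than it was used up, the net rates standing at 0.301. It stood at 32.9 % against 37.9 % of isomer of the product A. The flask consumed 88.9 % of its starting material, so the unread share gives 16.5 %, and isomer of the product B plus intermediate held 18.0 %. With 5.00 equiv of coupling partner, 1.69 % of the starting material remained, so the share gives 18.3 %; that neighbour's computed isomer of the product B plus intermediate came to 19.2 %.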